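(The data were computed with constants of no real substance, and the scatter is random.)

If you count the part of the charge not in links, 1−L, instead of the links L (both as fractions of the first end groups charged), the flask folds into one dimensionless number, N = L/(1−L). This is links made per unit of charge not in links. For a lone second-order step with equal charges it equals rate constant × charge × time, the Damköhler number.

| flask | first end groups | second end groups | temperature | remark | time |
|---|---|---|---|---|---|
| dusk | 0.050 M | 0.98 equiv | 0 °C | run made earlier |  |
| spring | 0.025 M | 0.98 equiv | 11 °C | run made earlier |  |
| noon | 0.038 M | 0.98 equiv | 0 °C | run made earlier |  |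
| cedar | 0.050 M (fed, over 12 min) | 0.980 equiv |  | the addition at −25 °C, then warmed to 5 °C; the feed brings no volume worth counting | 30 min |
| oak | 0.050 M | 0.980 equiv (fed, over 12 min) | 5 °C | all else is in the flask from the start; the feed brings no volume worth counting | 30 min |
| maple | 0.050 M (fed, over 12 min) | 0.980 equiv | 5 °C | all else is in the flask from the start; the feed brings no volume worth counting | 30 min |
| elm | 0.050 M | 0.980 equiv | 5 °C | everything together at the start | 30 min |

- dusk (time / min: links / %, first end groups / %): 2.00: 28.7, 47.9; 6.00: 45.9, 17.3; 10.0: 54.0, 11.2; 15.0: 57.5, 8.2; 25.0: 64.5, 7.2; 30.0: 68.1, 6.1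
- spring (time / min: links / %, first end groups / %): 2.50: 28.1, 29.1; 8.00: 47.0, 18.4; 12.0: 56.0, 15.0; 20.0: 66.2, 10.6; 30.0: 72.8, 7.1; 40.0: 76.4, 5.7
- noon (time / min: links / %, first end groups / %): 2.50: 27.7, 44.3; 8.00: 44.1, 15.8; 12.0: 48.8, 11.7; 20.0: 56.2, 10.0; 30.0: 62.2, 8.1; 40.0: 65.9, 6.1

(scatter of a reading: 0.5 percentage points)

- on the list of suspects stand: first end groups <-> dormant form; first end groups + second end groups -> links + released group; first end groups + released group -> side product

* which flask leads in amount of links, in percent of the first end groups charged ("all alike" within 1.5 percentage points) (cedar / oak / maple / elm / all alike)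
* how much links is there at the end, in percent of the first end groups charged: cedar
* how much links is there at the end, in percent of the first end groups charged: oak
* how much links is there at the end, in percent of the first end groups charged: maple
* how much links is there at the end, in percent of the first end groups charged: elm

At 30.0 min, the dusk run reads N = 2.13 and the noon run 1.65. Their ratio, 1.29, follows the charge ratio, 1.32. Per unit charge, the spring run stands 2.51 times above dusk, and interpolating that factor logarithmically to 5 °C gives elm N = 3.24, so I expect 76.4% links.

Between 15.0 min and 30.0 min the dusk readings have N growing as time to the power p = 0.658. I count a steady feed as half its time lost, which gives maple and oak 2.80, or 73.7%. I count cedar's cold feed as wholly lost, which gives 2.32, or 69.9%. So in my reckoning elm leads.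

One number is not enough, though: it gives oak and maple the same 2.80. At 6.00 min the dusk run reads 36.8% of its charge in neither links nor first end groups, and in oak the first end groups stand in the flask while the second end groups are still being fed, so I put oak below maple, without a figure of its own.

The forecast says elm 73%, maple 70% and cedar 66%, each below my figure, and oak 63%, and of cedar “little reaction in the cold, then a short warm period”. The flasks give elm 73.7%, maple 70.3%, cedar 67.8% and oak 67.0%.

    first end groups ⇌ dormant form (K = 1.90, k = 0.330 min⁻¹, Ea = 77.0 kJ mol⁻¹, ΔH = −29.0 kJ mol⁻¹)
    first end groups + second end groups → links + released group (k = 7.20 M⁻¹ min⁻¹, Ea = 46.0 kJ mol⁻¹)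
    first end groups + released group → side product (k = 1.20 M⁻¹ min⁻¹, Ea = 62.0 kJ mol⁻¹)
    (constants at 5 °C)

Elm's N reads back as 2.80, less than my 3.24, and oak's as 2.03. Now read oak at 80 min instead. Keeping half the feed time lost and the same p, I reckon its N at 4.26, which puts links at 81.0%. That neighbouring flask holds 14.5% side product and 81.0% links.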